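**Assumptions (one line each)**
- Methyl D‑erythrofuranoside (6) is used as its anomeric mixture (β drawn); its anomeric carbon becomes the sp² carbon C6, so that configuration is irrelevant.
- The benzotetramisole enantiomer in Step 2 is the one that delivers the (S)‑ester 4; the assignment would be confirmed by correlation.
- Iridoid numbering (C1, O2, C3…C11) is used for positions throughout.

**Retrosynthetic overview**
1. Target ⇐ acetylation of the C11 alcohol ⇐ Stille hydroxymethylation of a C3=C4 dienyl triflate ⇐ bicyclic enone 10 (C4 ketone, C5=C6).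
2. Enone ⇐ intramolecular aldol condensation (C5–C6) of a keto‑furanoside; opening of the furanose releases C10–OH.
3. Key step: C8–C9 bond by intermolecular radical conjugate addition of the C3′ radical of methyl D‑erythrofuranoside (site‑selective C–H abstraction) to an Achmatowicz enone; this sets C8 (quaternary carbinol) and C9 together.
4. Ring order: pyran first (Achmatowicz; C1 set by catalytic dynamic kinetic acylation with the isovalerate that stays to the end), cyclopentene second (radical C–C, then aldol).

**Route**

Step 1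
Reactants: 1, furfuryl alcohol
Product: 2, 6‑hydroxy‑2H‑pyran‑3(6H)‑one (racemic, interconverting lactol)
Conditions: NBS, NaHCO3, NaOAc, THF/H2O (4:1), 0 °C
Reagents that add atoms: water, O
Why: Achmatowicz oxidative ring expansion of a 2‑furylcarbinol gives the pyranone that already contains C1, O2, C3, C4, C5 and C9.

Step 2
Reactants: 2; 3, isovaleric acid
Product: 4, (2S)‑5‑oxo‑5,6‑dihydro‑2H‑pyran‑2‑yl 3‑methylbutanoate
Conditions: 3, Piv2O, i‑Pr2NEt, benzotetramisole (5 mol %), toluene, −20 °C
Reagents that add atoms: none (Piv2O only activates 3 as the mixed anhydride)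
Why: Isothiourea‑catalysed dynamic kinetic asymmetric acylation; the lactol epimerises through ring opening while the chiral acyl‑isothiouronium acylates one anomer, which sets C1 (S) and installs the final C1 isovalerate.

Step 3
Reactants: 5, D‑erythrose
Product: 6, methyl β‑D‑erythrofuranoside, (2R,3R,4R)‑2‑methoxyoxolane‑3,4‑diol (with minor α‑anomer)
Conditions: MeOH, AcCl (0.1 equiv), 0 °C → rt; then NaHCO3
Reagents that add atoms: methanol, CO
Why: Fischer glycosidation (a tetrose can only give furanosides) masks the future C6 aldehyde and leaves the cis‑2,3‑diol free to direct the C–H abstraction.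

Step 4 (key step)
Reactants: 4 (1 equiv, added slowly); 6 (1.5 equiv)
Product: 7, methyl 3‑C‑[(2S,3S)‑2‑(3‑methylbutanoyloxy)‑5‑oxooxan‑3‑yl]‑β‑D‑erythrofuranoside. The cis‑2′,3′‑diol is retained, and on the oxanone ring the sugar is trans to the C1 ester.
Conditions: [Ir(dF(CF3)ppy)2(dtbbpy)]PF6 (1 mol %), quinuclidine (20 mol %), Ph2BOH (20 mol %), MeCN, 450 nm LEDs, rt
Reagents that add atoms: none
Why: Proposed new method: the tetracoordinate diphenylborinate of the cis‑diol makes the carbinol C–H bonds hydridic, and the quinuclidinium radical cation abstracts H3′ (H2′ is deactivated by the adjacent anomeric carbon); the tertiary α‑oxy radical reacts on the convex face of the cis‑fused borinate (retention at C8, anti to O7) and adds in Giese fashion to the enone β‑carbon anti to the pseudo‑axial C1 acyloxy group (sets C9), and because C8's ring partner later changes from C10 to C9, the retained cis‑diol becomes the trans C7–O/C8–OH of the target; closest known reactions are borinic‑acid/quinuclidine/photoredox C–H alkylation of glycoside cis‑diols with acrylates (net retention) and anti‑selective tertiary‑radical additions to 5‑alkoxybutenolides and 6‑alkoxypyranones.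

Step 5
Reactants: 7; 3, isovaleric acid
Product: 8, the 2′‑O‑(3‑methylbutanoyl) ester of 7 (C7 isovalerate; tertiary C8–OH free)
Conditions: 3, EDC·HCl, DMAP (0.2 equiv), CH2Cl2, 0 °C → rt
Reagents that add atoms: none
Why: Steglich esterification acylates the secondary C7–OH selectively over the tertiary C8–OH, and doing it now avoids any later primary/secondary differentiation once C10–OH is released.

Step 6
Reactants: 8
Product: 9, (1S,6S,7R,7aS)‑7‑hydroxy‑7‑(hydroxymethyl)‑4‑oxo‑1,3,4,6,7,7a‑hexahydrocyclopenta[c]pyran‑1,6‑diyl bis(3‑methylbutanoate)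
Conditions: TFA/H2O (9:1), CH2Cl2, 0 °C → rt; then TsOH·H2O (10 mol %), PhMe, 50 °C
Reagents that add atoms: none (MeOH is lost)
Why: Acid cleavage of the methyl furanoside gives the C6 aldehyde/oxocarbenium, which undergoes 5‑(enolexo) intramolecular aldol condensation with the C4 ketone enol at C5; dehydration (or retro‑oxa‑Michael of the bridged ether) gives the C5=C6 enone and frees C10–OH, with no stereocentre created and the acyl acetal at C1 surviving because it ionises far more slowly than a furanoside.

Step 7
Reactants: 9
Product: 10, (1S,6S,7R,7aS)‑7‑(acetoxymethyl)‑7‑hydroxy‑4‑oxo‑1,3,4,6,7,7a‑hexahydrocyclopenta[c]pyran‑1,6‑diyl bis(3‑methylbutanoate)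
Conditions: Ac2O, pyridine, CH2Cl2, 0 °C
Reagents that add atoms: acetic anhydride, CC(=O)OC(C)=O
Why: Chemoselective acetylation of the only primary alcohol (the tertiary C8–OH is inert without DMAP); immediate capping prevents O7→O10 isovaleryl migration.

Step 8
Reactants: 10
Product: 11, (1S,6S,7R,7aS)‑7‑(acetoxymethyl)‑7‑hydroxy‑4‑(trifluoromethylsulfonyloxy)‑1,6,7,7a‑tetrahydrocyclopenta[c]pyran‑1,6‑diyl bis(3‑methylbutanoate)
Conditions: KHMDS (2.1 equiv), THF, −78 °C; then Comins' reagent, −78 °C
Reagents that add atoms: N‑(5‑chloro‑2‑pyridyl)bis(trifluoromethanesulfonimide), O=S(=O)(N(c1ccc(Cl)cn1)S(=O)(=O)C(F)(F)F)C(F)(F)F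
Why: Kinetic α′‑deprotonation of the cross‑conjugated enone at C3 and O‑triflation give the C3=C4–C5=C6 dienol ether pattern of the target; the first equivalent of base is consumed by C8–OH, and no β‑leaving group is available to the enolate.

Step 9
Reactants: 11
Product: 12, (1S,6S,7R,7aS)‑7‑(acetoxymethyl)‑7‑hydroxy‑4‑(hydroxymethyl)‑1,6,7,7a‑tetrahydrocyclopenta[c]pyran‑1,6‑diyl bis(3‑methylbutanoate)
Conditions: Bu3SnCH2OH, Pd(PPh3)4 (5 mol %), CuI (10 mol %), LiCl, THF, 50 °C
Reagents that add atoms: (tributylstannyl)methanol, OC[Sn](CCCC)(CCCC)CCCC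
Why: Kosugi–Migita–Stille hydroxymethylation of the dienyl triflate installs C11 at the alcohol oxidation level under neutral conditions that leave the esters and the acyl acetal intact.

Step 10
Reactants: 12
Product: 13, 10‑acetoxyvaltrathydrin, [(1S,6S,7R,7aS)‑4,7‑bis(acetoxymethyl)‑7‑hydroxy‑1‑(3‑methylbutanoyloxy)‑1,6,7,7a‑tetrahydrocyclopenta[c]pyran‑6‑yl] 3‑methylbutanoate
Conditions: Ac2O, pyridine, 0 °C → rt
Reagents that add atoms: acetic anhydride, CC(=O)OC(C)=O
Why: Acetylation of the primary allylic C11–OH; the hindered tertiary C8–OH stays free, giving the target.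

**Compound list**
1 | furfuryl alcohol | OCc1ccco1 | starting material
2 | 6‑hydroxy‑2H‑pyran‑3(6H)‑one (racemic) | O=C1COC(O)C=C1 | intermediate
3 | isovaleric acid | CC(C)CC(=O)O | starting material
4 | (2S)‑5‑oxo‑5,6‑dihydro‑2H‑pyran‑2‑yl 3‑methylbutanoate | O=C1CO[C@@H](OC(=O)CC(C)C)C=C1 | intermediate
5 | D‑erythrose | O=C[C@H](O)[C@H](O)CO | starting material
6 | methyl β‑D‑erythrofuranoside | CO[C@H]1[C@H](O)[C@H](O)CO1 | intermediate
7 | Giese adduct (C8–C9 bond formed) | O=C1CO[C@@H](OC(=O)CC(C)C)[C@@H](C1)[C@@]2(O)CO[C@@H](OC)[C@@H]2O | intermediate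
8 | C7 isovalerate of 7 | O=C1CO[C@@H](OC(=O)CC(C)C)[C@@H](C1)[C@@]2(O)CO[C@@H](OC)[C@@H]2OC(=O)CC(C)C | intermediate
9 | bicyclic enone diol | O=C1CO[C@@H](OC(=O)CC(C)C)[C@H]2C1=C[C@H](OC(=O)CC(C)C)[C@]2(O)CO | intermediate
10 | C10 acetate of 9 | O=C1CO[C@@H](OC(=O)CC(C)C)[C@H]2C1=C[C@H](OC(=O)CC(C)C)[C@]2(O)COC(C)=O | intermediate
11 | dienyl triflate | O=S(=O)(OC1=CO[C@@H](OC(=O)CC(C)C)[C@H]2C1=C[C@H](OC(=O)CC(C)C)[C@]2(O)COC(C)=O)C(F)(F)F | intermediate
12 | C11 alcohol | OCC1=CO[C@@H](OC(=O)CC(C)C)[C@H]2C1=C[C@H](OC(=O)CC(C)C)[C@]2(O)COC(C)=O | intermediate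
13 | 10‑acetoxyvaltrathydrin | CC(=O)OCC1=CO[C@@H](OC(=O)CC(C)C)[C@H]2C1=C[C@H](OC(=O)CC(C)C)[C@]2(O)COC(C)=O | target

**Totals**
Total steps: 10. Longest linear sequence: 9 (steps 1, 2, 4–10 from furfuryl alcohol).

**Steps most likely to fail, with fallbacks**
1. Step 4 (radical coupling). Risks: H2′ versus H3′ abstraction, amine‑induced loss of isovalerate from 4 (oxidopyrylium formation), and congestion at the new quaternary centre. Fallback: change the radical precursor and the HAT manifold to base‑free decatungstate (TBADT, 390 nm) abstraction from 2‑O‑isovaleryl‑D‑erythronolactone, whose only hydridic carbinol C–H is C3′. The lactone carbonyl would then be brought to the aldehyde level (ketone as TBS enol ether, Sia2BH to the lactol, Mukaiyama‑type closure), at a cost of about two steps.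
2. Step 6 (acid aldol condensation). Risks: C7 epimerisation or elimination in the α‑acyloxy aldehyde, partial loss of the C1 ester, and acyl migration to C10–OH. Fallback: preform the C4=C5 silyl enol ether of 8 and close the ring by TMSOTf‑promoted intramolecular Mukaiyama addition to the furanosyl oxocarbenium, giving the bridged 2‑oxabicyclo[2.2.1]heptanone. A separate mild DBU retro‑oxa‑Michael then gives 9 without ever generating the free aldehyde.
3. Step 8 (and the Pd step 9). Risks: alkoxide‑triggered acetyl migration or vinylogous retro‑aldol, γ‑deprotonation at C7, and Pd(0) ionisation of the allylic C7 isovalerate. Fallback: abandon the enolate/cross‑coupling sequence and convert the C4 ketone of 10 with dimethylsulfonium methylide into the vinyl spiro‑epoxide (C4–O–C11). Eliminative opening with TMSOTf/2,6‑lutidine toward C3–H gives the 4‑(silyloxymethyl)‑3,5‑diene, and HF·pyridine then gives 12 without palladium.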